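## The problem

Sarothralin (20) is made of three six-membered carbocycles joined only through single atoms: an aromatic acylphloroglucinol ring A, a dearomatised ring B (a 2-isobutyryl-4,4-dimethylcyclohexane-1,3,5-trione written as its dienol) and a phenyl ring. Ring A is numbered here C1 (benzoyl), C2 (OH), C3 (bridge CH2), C4 (OH), C5 (H), C6 (prenyloxy); the phenyl ring is held to C1 through a ketone and ring B to C3 through one methylene carbon. There is no stereocentre and no stereogenic double bond, so the difficulty is purely regiochemical: six different positions on ring A, three oxygens of which only O6 is alkylated, and a bridge that must sit between the two free hydroxyls and not at C5. Both ring carbons that flank the bridge are nucleophilic, so joining two finished rings with a one-carbon electrophile would give statistical and regioisomeric mixtures; the bridge carbon is better carried on one ring from the start. The fragile parts are the aryl prenyl ether (lost to protic and Lewis acids, to hydride-abstracting quinones and to hydrogenation), the enolised triketone of ring B (easily oxidised, O-alkylated or over-methylated) and the bridge itself, which can fragment to a quinone methide in base. The feature that opens the key step is that the ketone carbon on C1 and the ether oxygen on C6 are neighbours: an aryne across C1 and C6 can accept both from benzoic acid (9) in one operation, steered by the oxygen on C2, and the oxygen so delivered is the only free hydroxyl of the product, the one that must carry the prenyl group.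

## Retrosynthesis

**Bridge.** The first cut is the bond between the bridge carbon and C4 of ring B in 20. The carbon stays on ring A as the C3 methyl group of benzophenone 15, and ring B is released as acyltrione 18. The neighbouring cut, between the bridge carbon and ring A, would leave the choice between C3 and C5 of ring A open; with the carbon already on C3 the site is fixed by the starting material. The 31-carbon target falls into pieces of 19 and 12 carbons. Forward, 15 is oxidised at the methyl group to the ortho-quinone methide 19, which 18 captures at its only enolic CH. The oxidant must take the phenol and spare the prenyl ether and the enol of 18; hydride-abstracting quinones are set aside because they also cleave prenyl ethers.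

**Prenyl ether and protecting groups.** Benzophenone 15 is traced to its bis(methoxymethyl) ether 13 and, by cutting the O6–prenyl bond, to phenol 11 and 1-bromo-3-methylbut-2-ene (12). Prenylation of an unprotected trihydroxybenzophenone would go to the unchelated O4; in 11 the O6 hydroxyl is the only one present. The cost is that two acetals must later be removed beside an acid-labile allylic ether, which calls for a buffered, non-protic cleavage through the silyl ether 14.

**Key disconnection.** In 11 the C1–C(=O) bond and the C6–O bond are cut together, giving aryne 10 and benzoic acid (9); 10 is released from the ortho-silylaryl triflate 8. A Friedel–Crafts or Fries benzoylation of a protected phloroglucinol would need Lewis acids that strip acetals and would not by itself distinguish the oxygens. The aryne insertion forms both bonds under fluoride alone, places the benzoyl group next to O2 through the polarisation of the aryne, and leaves exactly O6 free. The forward reaction must add with the right orientation and must favour acyl transfer over protonation of the aryl anion.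

**Aryne precursor.** Triflate 8 is cut at the C–Si and O–S bonds back to bromophenol 5. O-Silylation (6), bromine–lithium exchange and retro-Brook shift give phenoxide 7, which is triflated. Bromophenol 5 comes from phenol 4 by bromination; 4 is symmetric, its para position is blocked, and both ortho positions are the same, so no regiochemical question arises.

**Phenol 4.** The C–O bond of 4 is cut to arene 2, the bis(methoxymethyl) ether of 2-methylbenzene-1,3-diol (1). C5–H of 2 is the only ring hydrogen without an ortho neighbour, so sterically governed C–H borylation (boronate 3) and oxidation place the hydroxyl there. Starting instead from the corresponding methylated triol and telling its three hydroxyls apart by selective silylation would cost several more steps and rest on a modest steric bias.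

**Ring B.** Acyltrione 18 is cut at its two C–CH3 bonds to the acylphloroglucinol 17, and 17 at the aryl–acyl bond to benzene-1,3,5-triol (16). Both forward steps are classical; the methylation must be held at the gem-dimethyl stage.

## Roads not taken

**Alternative 1:** Ring A itself is cut into the four-carbon unit 2-methyl-3-(triisopropylsilyloxy)cyclobut-2-en-1-one A2 and the two-carbon unit (triisopropylsilyloxy)ethyne A3. On heating, A2 opens to a vinylketene that adds A3 in a (2+2) sense; the new cyclobutenone opens again, and a six-electron electrocyclisation with tautomerisation gives 4-methyl-3,5-bis(triisopropylsilyloxy)phenol A1.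
- Merits: the substitution pattern of A1 follows from the connectivity of the partners, and the one free hydroxyl is the one para to methyl. The other two oxygens carry silyl groups that fluoride removes with no threat to a prenyl ether. In this respect it is better than the chosen plan, which must remove acetals beside the prenyl group (step 7).
- Weak points: A1 is the silyl analogue of phenol 4, which is reached here in two steps from a commercial arene, whereas A2 and A3 each need several steps and A3 is sensitive. The benzannulation rebuilds a ring that can be bought and solves neither the benzoyl group nor the bridge. The silyl ethers also rule out a fluoride-triggered aryne, so the ketone would have to come from a separate Fries-type step.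
- Comparison: against the better protecting groups, the chosen plan offers a shorter approach to the key intermediate and a key step that makes two bonds of the target.

**Alternative 2:** Ring B is cut between the acyl-bearing carbon and a ring carbonyl to give the open-chain methyl 2-{[2,6-bis(methoxymethoxy)-4-(3-methylbut-2-en-1-yloxy)phenyl]methyl}-4,4,8-trimethyl-3,5,7-trioxononanoate A5. Base closes it by Dieckmann condensation (the methylene between two ketones attacks the ester) to 4-{[2,6-bis(methoxymethoxy)-4-(3-methylbut-2-en-1-yloxy)phenyl]methyl}-3,5-dihydroxy-6,6-dimethyl-2-(2-methylpropanoyl)cyclohexa-2,4-dien-1-one A4.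
- Merits: the gem-dimethyl carbon and the bridge are in the chain from the outset, and the aryl ring of A4 is symmetric. No methylation has to be stopped halfway (step 9) and no methyl group is oxidised beside an enol (step 10). On both counts it is stronger than the chosen plan.
- Weak points: A4 has no benzoyl group. It would be introduced last, next to the enols of ring B (O-acylation) and an aryl prenyl ether that Friedel–Crafts Lewis acids cleave, and two acetals would still have to come off. A5, with three ketones, a quaternary carbon and an ester, is long to assemble and can undergo retro-Claisen cleavage or close through oxygen.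
- Comparison: the chosen plan installs the benzophenone early, on a robust aromatic intermediate, in the step that also singles out O6. It accepts the risk of step 10 in exchange.

**Alternative 3:** Ring A is cut between C1 and C2 to the open-chain methyl (4E)-2-methyl-5-(3-methylbut-2-en-1-yloxy)-3,7-dioxo-7-phenylhept-4-enoate A7, whose prenyl enol ether stands for the C6 carbonyl of a polyketide chain. Base removes a proton from the carbon α to the benzoyl group (also the vinylogous position of the alkoxy enone); this carbon attacks the ester, the alkoxide is lost and the ring aromatises to [2,4-dihydroxy-3-methyl-6-(3-methylbut-2-en-1-yloxy)phenyl](phenyl)methanone A6, which is the same compound as 15.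
- Merits: 15 would be reached with no protecting group, so the acetal removal of step 7 would not arise. If A7 were at hand, this road would be as good as or better than the chosen one in step count up to 15.
- Weak points: A7 needs an O-prenylation of a tricarbonyl chain with defined site and geometry. It is an allyl vinyl ether and can rearrange in the Claisen sense to a C-prenyl compound. The same base can close the chain the other way (aldol onto the benzoyl ketone, or through oxygen to a pyranone) or expel the alkoxy group by β-elimination.
- Comparison: the chosen plan keeps an aromatic ring of fixed substitution throughout and has a key step of defined orientation, at the price of four steps to 8 and of protecting groups.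

Key step: step 5

Remark: 20 has no stereocentre; ring B and its precursors are drawn as the 3,5-dihydroxy-dienone tautomer of the target SMILES, which stands for all rapidly exchanging enol forms.
Remark: ring A is sourced from 2-methylbenzene-1,3-diol (1), which gives phenol 4 without having to differentiate three hydroxyls.

## Route

Step 1
Reactants: 1 2-methylbenzene-1,3-diol
Product: 2 1,3-bis(methoxymethoxy)-2-methylbenzene
Conditions: NaH, MOMCl, DMF, 0 °C → rt
Reagents that add atoms: chloromethyl methyl ether, COCCl
Why: Double Williamson-type O-alkylation of the bis-phenoxide with the reactive α-chloro ether; the MOM acetals tolerate the organolithium, fluoride and carbonate steps ahead and need neither hydrogenolysis nor a hard Lewis acid for removal.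

Step 2
Reactants: 2 1,3-bis(methoxymethoxy)-2-methylbenzene
Product: 4 3,5-bis(methoxymethoxy)-4-methylphenol, via aryl pinacol boronate 3 (not isolated)
Conditions: [Ir(OMe)(cod)]2 (cat.), 4,4′-di-tert-butyl-2,2′-bipyridine (cat.), HBpin, THF, 60 °C; then aq NaOH, 30% H2O2, 0 °C → rt
Reagents that add atoms: hydrogen peroxide, OO (the new oxygen of 4); pinacolborane, CC1(C)OBOC1(C)C (boron of intermediate 3 only)
Why: Sterically governed iridium-catalysed aromatic C–H borylation: C5 of 2 is the only ring C–H without an ortho substituent, so boron enters para to the methyl group to give 3. Basic peroxide then oxidises the C–B bond with 1,2-aryl shift from boron to oxygen, and the alkaline medium spares the acetals.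

Step 3
Reactants: 4 3,5-bis(methoxymethoxy)-4-methylphenol
Product: 5 2-bromo-3,5-bis(methoxymethoxy)-4-methylphenol
Conditions: NBS (1.0 equiv), CH2Cl2, −78 → −20 °C
Reagents that add atoms: N-bromosuccinimide, O=C1CCC(=O)N1Br
Why: Electrophilic aromatic bromination of a strongly activated phenol; the para position is blocked by the methyl group and the two ortho positions are equivalent by symmetry, so only over-bromination has to be held back by one equivalent of reagent at low temperature.

Step 4
Reactants: 5 2-bromo-3,5-bis(methoxymethoxy)-4-methylphenol
Product: 8 3,5-bis(methoxymethoxy)-4-methyl-2-(trimethylsilyl)phenyl trifluoromethanesulfonate, via aryl trimethylsilyl ether 6 (not isolated), via lithium 2-silylphenolate 7 (not isolated)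
Conditions: (Me3Si)2NH, THF, 65 °C, then evaporation; n-BuLi, THF, −100 °C; Tf2O, −100 → −78 °C; aq NaHCO3
Reagents that add atoms: hexamethyldisilazane, C[Si](C)(C)N[Si](C)(C)C; trifluoromethanesulfonic anhydride, O=S(=O)(OS(=O)(=O)C(F)(F)F)C(F)(F)F
Why: One-flask conversion of an ortho-bromophenol into an ortho-silylaryl triflate: O-silylation to 6, bromine–lithium exchange (faster at −100 °C than acetal-directed ring lithiation) and anionic 1,3-silyl shift from oxygen to carbon (retro-Brook) give phenoxide 7, which Tf2O traps on oxygen.

Step 5
Reactants: 8 3,5-bis(methoxymethoxy)-4-methyl-2-(trimethylsilyl)phenyl trifluoromethanesulfonate; 9 benzoic acid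
Product: 11 [6-hydroxy-2,4-bis(methoxymethoxy)-3-methylphenyl](phenyl)methanone, via aryne 10 (not isolated)
Conditions: CsF (4 equiv, dried), 9 (1.2 equiv), THF, 125 °C, sealed tube
Reagents that add atoms: none
Why: Fluoride attacks silicon of 8 and triflate is expelled, releasing aryne 10 across C1 and C6 (ring A numbering of the target). Benzoate, formed from 9 and CsF, adds through oxygen to C6, the terminus remote from the C2 methoxymethoxy group, because that alkoxy group polarises the strained triple bond so that the developing aryl anion sits at C1 beside the inductively withdrawing oxygen, and C6 with only hydrogen next to it is also the open terminus. The C1 anion then attacks the neighbouring ester carbonyl through a four-membered transition structure and the ester C–O bond breaks, so the benzoyl group arrives on C1 and the oxygen stays on C6 as a phenoxide that is protonated on work-up. The closest known reaction type is the fluoride-induced insertion of arynes into the C–O bond of carboxylic acids to give ortho-hydroxyaryl ketones, run hot in THF because heat favours the acyl shift over protonation of the aryl anion. No ring is closed and no stereocentre is formed. Two selectivities are needed: orientation of addition across the aryne, secured by the C2 alkoxy group and the unhindered C6, and acyl shift against simple O-arylation, secured by the high temperature, dry CsF and only a slight excess of acid. The acetals and the methyl group should be inert to CsF, and the chelated phenoxide of the product is a poor partner for a second aryne.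

Step 6
Reactants: 11 [6-hydroxy-2,4-bis(methoxymethoxy)-3-methylphenyl](phenyl)methanone; 12 1-bromo-3-methylbut-2-ene
Product: 13 [2,4-bis(methoxymethoxy)-3-methyl-6-(3-methylbut-2-en-1-yloxy)phenyl](phenyl)methanone
Conditions: K2CO3, acetone, 56 °C
Reagents that add atoms: none
Why: Williamson ether synthesis; 11 has one hydroxyl only, so the site of prenylation was decided in step 5, and carbonate in acetone is enough to alkylate the chelated ortho-hydroxy ketone by SN2 attack at the primary allylic bromide without Claisen rearrangement.

Step 7
Reactants: 13 [2,4-bis(methoxymethoxy)-3-methyl-6-(3-methylbut-2-en-1-yloxy)phenyl](phenyl)methanone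
Product: 15 [2,4-dihydroxy-3-methyl-6-(3-methylbut-2-en-1-yloxy)phenyl](phenyl)methanone, via bis(trimethylsilyl) ether 14 (not isolated)
Conditions: TMSOTf, 2,2′-bipyridyl, MeCN, 0 °C → rt; then H2O
Reagents that add atoms: trimethylsilyl trifluoromethanesulfonate, C[Si](C)(C)OS(=O)(=O)C(F)(F)F (silyl groups of intermediate 14 only; none remain in 15)
Why: Acetal cleavage by silyl triflate buffered with 2,2′-bipyridyl: the acetal oxygen is silylated, the methoxymethyl cation is held as a pyridinium salt and each aryl oxygen leaves as its TMS ether (14), so no free Brønsted acid meets the prenyl ether; water then hydrolyses the aryl silyl ethers. This non-protic MOM removal is established for aryl MOM ethers that carry acid-labile groups.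

Step 8
Reactants: 16 benzene-1,3,5-triol
Product: 17 2-methyl-1-(2,4,6-trihydroxyphenyl)propan-1-one
Conditions: i-PrCOCl (1 equiv), AlCl3, PhNO2/CH2Cl2, 0 → 50 °C; aq HCl
Reagents that add atoms: 2-methylpropanoyl chloride, CC(C)C(Cl)=O
Why: Friedel–Crafts C-acylation of the symmetric, highly activated triol; the first acyl group deactivates the ring and binds AlCl3 by chelation, so monoacylation is the normal outcome with one equivalent of acyl chloride.

Step 9
Reactants: 17 2-methyl-1-(2,4,6-trihydroxyphenyl)propan-1-one
Product: 18 3,5-dihydroxy-6,6-dimethyl-2-(2-methylpropanoyl)cyclohexa-2,4-dien-1-one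
Conditions: NaOMe, MeI (2 equiv), MeOH, 0 °C → rt; aq HCl
Reagents that add atoms: iodomethane, CI
Why: Dearomatising C-methylation of an acylphloroglucinol: the polyanion is alkylated at a ring carbon and the second methyl enters the same carbon because this gives the stabilised enolate of the vinylogous acid 18; a known route to acylfilicinic acids, with stoichiometry limiting tri- and tetramethylation.

Step 10
Reactants: 15 [2,4-dihydroxy-3-methyl-6-(3-methylbut-2-en-1-yloxy)phenyl](phenyl)methanone; 18 3,5-dihydroxy-6,6-dimethyl-2-(2-methylpropanoyl)cyclohexa-2,4-dien-1-one
Product: 20 sarothralin, 4-{[3-benzoyl-2,6-dihydroxy-4-(3-methylbut-2-en-1-yloxy)phenyl]methyl}-3,5-dihydroxy-6,6-dimethyl-2-(2-methylpropanoyl)cyclohexa-2,4-dien-1-one, via ortho-quinone methide 19 (not isolated)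
Conditions: Ag2O (1.1 equiv), TEMPO (cat.), 18 (2 equiv), THF, 0 °C → rt, dark
Reagents that add atoms: none
Why: Oxidative generation of an ortho-quinone methide from an ortho-methylphenol followed by Michael addition of a cyclic β-triketone: Ag2O with TEMPO as hydrogen-atom shuttle removes the phenolic and one benzylic hydrogen of 15 to give 19, which 18 attacks at its only enolic CH (C4), re-aromatising ring A. The oxidant does not abstract hydride from the prenyl ether as a high-potential quinone would, and the reaction type is known for C-alkylated acylphloroglucinols.

## Compound list

1 | 2-methylbenzene-1,3-diol | Cc1c(O)cccc1O | starting material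
2 | 1,3-bis(methoxymethoxy)-2-methylbenzene | COCOc1cccc(OCOC)c1C | intermediate
3 | 2-[3,5-bis(methoxymethoxy)-4-methylphenyl]-4,4,5,5-tetramethyl-1,3,2-dioxaborolane | COCOc1cc(B2OC(C)(C)C(C)(C)O2)cc(OCOC)c1C | intermediate
4 | 3,5-bis(methoxymethoxy)-4-methylphenol | COCOc1cc(O)cc(OCOC)c1C | intermediate
5 | 2-bromo-3,5-bis(methoxymethoxy)-4-methylphenol | COCOc1cc(O)c(Br)c(OCOC)c1C | intermediate
6 | [2-bromo-3,5-bis(methoxymethoxy)-4-methylphenoxy](trimethyl)silane | COCOc1cc(O[Si](C)(C)C)c(Br)c(OCOC)c1C | intermediate
7 | lithium 3,5-bis(methoxymethoxy)-4-methyl-2-(trimethylsilyl)phenolate | [Li+].[O-]c1cc(OCOC)c(C)c(OCOC)c1[Si](C)(C)C | intermediate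
8 | 3,5-bis(methoxymethoxy)-4-methyl-2-(trimethylsilyl)phenyl trifluoromethanesulfonate | C[Si](C)(C)c1c(OS(=O)(=O)C(F)(F)F)cc(OCOC)c(C)c1OCOC | intermediate
9 | benzoic acid | OC(=O)c1ccccc1 | starting material
10 | 1,2-didehydro-3,5-bis(methoxymethoxy)-4-methylbenzene (3,5-bis(methoxymethoxy)-4-methylbenzyne) | COCOC1=CC#CC(OCOC)=C1C | intermediate
11 | [6-hydroxy-2,4-bis(methoxymethoxy)-3-methylphenyl](phenyl)methanone | O=C(c1ccccc1)c1c(O)cc(OCOC)c(C)c1OCOC | intermediate
12 | 1-bromo-3-methylbut-2-ene | CC(C)=CCBr | starting material
13 | [2,4-bis(methoxymethoxy)-3-methyl-6-(3-methylbut-2-en-1-yloxy)phenyl](phenyl)methanone | CC(C)=CCOc1cc(OCOC)c(C)c(OCOC)c1C(=O)c1ccccc1 | intermediate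
14 | [3-methyl-6-(3-methylbut-2-en-1-yloxy)-2,4-bis(trimethylsilyloxy)phenyl](phenyl)methanone | CC(C)=CCOc1cc(O[Si](C)(C)C)c(C)c(O[Si](C)(C)C)c1C(=O)c1ccccc1 | intermediate
15 | [2,4-dihydroxy-3-methyl-6-(3-methylbut-2-en-1-yloxy)phenyl](phenyl)methanone | CC(C)=CCOc1cc(O)c(C)c(O)c1C(=O)c1ccccc1 | intermediate
16 | benzene-1,3,5-triol | Oc1cc(O)cc(O)c1 | starting material
17 | 2-methyl-1-(2,4,6-trihydroxyphenyl)propan-1-one | CC(C)C(=O)c1c(O)cc(O)cc1O | intermediate
18 | 3,5-dihydroxy-6,6-dimethyl-2-(2-methylpropanoyl)cyclohexa-2,4-dien-1-one | CC(C)C(=O)C1=C(O)C=C(O)C(C)(C)C1=O | intermediate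
19 | 4-benzoyl-5-hydroxy-6-methylidene-3-(3-methylbut-2-en-1-yloxy)cyclohexa-2,4-dien-1-one | C=C1C(=O)C=C(OCC=C(C)C)C(C(=O)c2ccccc2)=C1O | intermediate
20 | sarothralin, 4-{[3-benzoyl-2,6-dihydroxy-4-(3-methylbut-2-en-1-yloxy)phenyl]methyl}-3,5-dihydroxy-6,6-dimethyl-2-(2-methylpropanoyl)cyclohexa-2,4-dien-1-one | CC(C)=CCOc1cc(O)c(CC2=C(O)C(C)(C)C(=O)C(C(=O)C(C)C)=C2O)c(O)c1C(=O)c1ccccc1 | target

## Step count and least certain steps

Total step count: 10. Longest linear sequence: 8 steps (1 to 20 through steps 1–7 and 10); ring B takes steps 8 and 9 and joins in step 10.

**Step 10 (oxidative coupling), the least certain.** The one-electron oxidation may not stay at the methyl group. The phenoxyl radical of 15 can couple through the free C5 position, the enol of 18 can itself be oxidised and dimerise on silver, and the quinone methide can condense with itself before 18 reaches it.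
Fallback: from 15, the oxidation is separated from the carbon–carbon bond formation. 15 alone is treated with Ag2O and catalytic TEMPO in methanol, which traps 19 as the benzylic ether [2,4-dihydroxy-3-(methoxymethyl)-6-(3-methylbut-2-en-1-yloxy)phenyl](phenyl)methanone F1. F1 is then heated with 18 and NaOAc in toluene, where reversible loss of methanol regenerates 19 with no oxidant present and 18 adds to it, returning to the route at 20.

**Step 5 (key step).** The aryl anion may be protonated before the acyl shift, so that simple O-arylation takes over, since the acid and its bifluoride salt are proton sources. The crowded, electron-rich aryne may also be consumed by fluoride or by the product phenoxide.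
Fallback: from 5, the same aryl anion is reached without an aryne. Benzoylation (benzoyl chloride, Et3N, cat. DMAP, CH2Cl2) gives 2-bromo-3,5-bis(methoxymethoxy)-4-methylphenyl benzoate F2. Bromine–lithium exchange with n-BuLi in THF at −100 °C then triggers the anionic ortho-Fries 1,3-shift of the benzoyl group from oxygen to carbon, returning to the route at 11.

**Step 7 (acetal removal beside the prenyl ether).** The silylating Lewis acid may ionise the allylic aryl ether, or the hindered C2 acetal (between benzoyl and methyl) may react too slowly, so that forcing conditions cost the prenyl group.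
Fallback: from 11, the allylic ether is carried through the acid step in a form that acid does not touch. Allyl bromide and K2CO3 in acetone give [2,4-bis(methoxymethoxy)-3-methyl-6-(prop-2-en-1-yloxy)phenyl](phenyl)methanone F3. HCl in methanol at 50 °C removes both acetals to give [2,4-dihydroxy-3-methyl-6-(prop-2-en-1-yloxy)phenyl](phenyl)methanone F4. Cross-metathesis of F4 with excess 2-methylbut-2-ene and second-generation Grubbs catalyst, (H2IMes)(PCy3)Cl2Ru=CHPh, in CH2Cl2 at 40 °C converts the allyl into the prenyl ether, returning to the route at 15.

**Step 9 (gem-dimethylation).** Methylation may not stop cleanly: mono-, tri- and tetramethylation and O-methylation compete because all ring carbons of the polyanion are nucleophilic.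
Fallback: from 16, the ring positions that must not be methylated are blocked first. Double acetylation (Ac2O, BF3·OEt2) gives 1,1′-(2,4,6-trihydroxy-1,3-phenylene)di(ethan-1-one) F5, which has one free ring carbon. NaOMe and MeI give 2,4-diacetyl-3,5-dihydroxy-6,6-dimethylcyclohexa-2,4-dien-1-one F6. Hot aqueous H2SO4 removes both acetyl groups to give 3,5-dihydroxy-4,4-dimethylcyclohexa-2,5-dien-1-one F7 (filicinic acid). C-Acylation of F7 with 2-methylpropanoyl chloride and AlCl3 returns to the route at 18.

## Further compounds

F1 | step 10 | [2,4-dihydroxy-3-(methoxymethyl)-6-(3-methylbut-2-en-1-yloxy)phenyl](phenyl)methanone | COCc1c(O)cc(OCC=C(C)C)c(C(=O)c2ccccc2)c1O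
F2 | step 5 | 2-bromo-3,5-bis(methoxymethoxy)-4-methylphenyl benzoate | COCOc1cc(OC(=O)c2ccccc2)c(Br)c(OCOC)c1C
F3 | step 7 | [2,4-bis(methoxymethoxy)-3-methyl-6-(prop-2-en-1-yloxy)phenyl](phenyl)methanone | C=CCOc1cc(OCOC)c(C)c(OCOC)c1C(=O)c1ccccc1
F4 | step 7 | [2,4-dihydroxy-3-methyl-6-(prop-2-en-1-yloxy)phenyl](phenyl)methanone | C=CCOc1cc(O)c(C)c(O)c1C(=O)c1ccccc1
F5 | step 9 | 1,1′-(2,4,6-trihydroxy-1,3-phenylene)di(ethan-1-one) | CC(=O)c1c(O)cc(O)c(C(C)=O)c1O
F6 | step 9 | 2,4-diacetyl-3,5-dihydroxy-6,6-dimethylcyclohexa-2,4-dien-1-one | CC(=O)C1=C(O)C(C(C)=O)=C(O)C(C)(C)C1=O
F7 | step 9 | 3,5-dihydroxy-4,4-dimethylcyclohexa-2,5-dien-1-one (filicinic acid) | O=C1C=C(O)C(C)(C)C(O)=C1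
A1 | alternative 1 | 4-methyl-3,5-bis(triisopropylsilyloxy)phenol | Cc1c(O[Si](C(C)C)(C(C)C)C(C)C)cc(O)cc1O[Si](C(C)C)(C(C)C)C(C)C
A2 | alternative 1 | 2-methyl-3-(triisopropylsilyloxy)cyclobut-2-en-1-one | CC1=C(O[Si](C(C)C)(C(C)C)C(C)C)CC1=O
A3 | alternative 1 | (triisopropylsilyloxy)ethyne | C#CO[Si](C(C)C)(C(C)C)C(C)C
A4 | alternative 2 | 4-{[2,6-bis(methoxymethoxy)-4-(3-methylbut-2-en-1-yloxy)phenyl]methyl}-3,5-dihydroxy-6,6-dimethyl-2-(2-methylpropanoyl)cyclohexa-2,4-dien-1-one | CC(C)=CCOc1cc(OCOC)c(CC2=C(O)C(C)(C)C(=O)C(C(=O)C(C)C)=C2O)c(OCOC)c1
A5 | alternative 2 | methyl 2-{[2,6-bis(methoxymethoxy)-4-(3-methylbut-2-en-1-yloxy)phenyl]methyl}-4,4,8-trimethyl-3,5,7-trioxononanoate (racemic) | COC(=O)C(Cc1c(OCOC)cc(OCC=C(C)C)cc1OCOC)C(=O)C(C)(C)C(=O)CC(=O)C(C)C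
A6 | alternative 3 | [2,4-dihydroxy-3-methyl-6-(3-methylbut-2-en-1-yloxy)phenyl](phenyl)methanone | CC(C)=CCOc1cc(O)c(C)c(O)c1C(=O)c1ccccc1
A7 | alternative 3 | methyl (4E)-2-methyl-5-(3-methylbut-2-en-1-yloxy)-3,7-dioxo-7-phenylhept-4-enoate (racemic) | COC(=O)C(C)C(=O)/C=C(/OCC=C(C)C)CC(=O)c1ccccc1
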